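**Retrosynthetic overview**
1. The target comes from a fully benzylated flavanone–flavone 7''-sulfate that carries a benzyl ester on C3, by global hydrogenolysis and loss of CO2 from C3. That compound comes from a spiro β-keto lactone by alkoxide opening and sulfation of the phenoxide set free.
2. The spiro lactone comes from a single [4+2] annulation that forms O1–C2 and C3–C4 of flavanone ring C. The partners are a pentafluorophenyl salicylate (ring A, O1, C4) and a 4-benzyloxybenzylidene lactone (C2=C3, ring B, the whole flavone unit).
3. Enabling feature: C3 is bonded to C8'' of ring A of the flavone unit, and C8'' is ortho to O7''. A carbonyl bridge O7''–C(=O)–C3 closes a five-membered benzofuran-2(3H)-one ring that is not in the target. This ring makes C2 electrophilic and turns C3 into an aromatic 2-oxidobenzofuran enolate after addition. It also keeps C3 quaternary so that C2 cannot racemise, and on opening it frees only O7'', the sulfation site.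
4. The benzylidene lactone comes from a Knoevenagel condensation of 4-benzyloxybenzaldehyde with a lactone made from luteolin (catechol ketal, 7-O-allylation, 5-O-benzylation, Claisen shift to C8, alkene cleavage, lactol oxidation).
5. Ring order: the three flavone rings come with luteolin, then the temporary lactone ring, then flavanone ring C (key step), then the lactone ring is cleaved.

Key step: step 11

Assumption: luteolin-derived compounds carry ordinary flavone locants before the coupling, and afterwards unprimed locants denote the flavanone unit and double-primed locants the flavone unit; the target is taken as the free hydrogen sulfate as drawn and is released from its lithium salt only at the end; the sense of induction of the cinchona squaramide has to be assigned in the first run, so the quinidine-derived catalyst is written and its quinine-derived pseudo-enantiomer is the alternative.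

Step 1
Reactants: 1 luteolin
Product: 2 3',4'-O-diphenylmethylene-luteolin
Conditions: Ph2CCl2 (1.5 equiv), Ph2O, 175 °C
Reagents that add atoms: dichlorodiphenylmethane ClC(Cl)(c1ccccc1)c1ccccc1
Why: Ketalisation, a known selective protection of catechol-type flavonoids, should work because only the ring B catechol can close a five-membered 1,3-benzodioxole, which leaves the 5- and 7-hydroxyls free.

Step 2
Reactants: 2 3',4'-O-diphenylmethylene-luteolin
Product: 3 7-O-allyl-3',4'-O-diphenylmethylene-luteolin
Conditions: allyl bromide (1.05 equiv), K2CO3, DMF, rt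
Reagents that add atoms: allyl bromide C=CCBr
Why: Williamson etherification should go to O7 only, because the 7-OH is the most acidic hydroxyl (vinylogous acid of the C4 carbonyl) whereas the 5-OH is held in a hydrogen bond to C4=O.

Step 3
Reactants: 3 7-O-allyl-3',4'-O-diphenylmethylene-luteolin
Product: 4 7-O-allyl-5-O-benzyl-3',4'-O-diphenylmethylene-luteolin
Conditions: BnBr, K2CO3, DMF, 70 °C
Reagents that add atoms: benzyl bromide BrCc1ccccc1
Why: Williamson etherification under forcing conditions alkylates the remaining chelated 5-OH and gives the fully O-alkylated ring A needed for a clean rearrangement.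

Step 4
Reactants: 4 7-O-allyl-5-O-benzyl-3',4'-O-diphenylmethylene-luteolin
Product: 5 8-C-allyl-5-O-benzyl-3',4'-O-diphenylmethylene-luteolin (7-OH free)
Conditions: PhNEt2, 200 °C
Reagents that add atoms: none
Why: In the aromatic Claisen rearrangement of 7-allyloxychromones the C7–C8 bond has the higher double-bond character, so the allyl group should migrate mainly to C8 and O7 is set free again.

Step 5
Reactants: 5 8-C-allyl-5-O-benzyl-3',4'-O-diphenylmethylene-luteolin
Product: 8 lactol (2-hydroxy-2,3-dihydrofuran ring fused to C7–C8 of the flavone; racemic at the hemiacetal carbon), via diol 6 (not isolated), via aldehyde 7 (not isolated)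
Conditions: OsO4 (2 mol %), NaIO4, 2,6-lutidine, dioxane/H2O, rt
Reagents that add atoms: osmium tetroxide O=[Os](=O)(=O)=O (delivers the oxygen); sodium periodate [Na+].[O-]I(=O)(=O)=O (terminal oxygen source)
Why: In the Lemieux–Johnson cleavage OsO4 should dihydroxylate the terminal alkene in preference to the electron-poor C2=C3 bond of the flavone, NaIO4 cleaves the diol, and the arylacetaldehyde is trapped by the ortho 7-OH as a five-membered lactol.

Step 6
Reactants: 8 lactol
Product: 9 lactone of (5-benzyloxy-7-hydroxyflavon-8-yl)acetic acid (benzofuran-2(3H)-one ring fused to C7–C8 of the protected luteolin)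
Conditions: Ag2CO3 on Celite, toluene, reflux
Reagents that add atoms: none
Why: The Fétizon oxidation converts a lactol into the lactone under neutral conditions that should leave benzyl ether, ketal and flavone untouched.

Step 7
Reactants: 9 lactone; 10 4-(benzyloxy)benzaldehyde
Product: 11 (Z)-4-benzyloxybenzylidene lactone
Conditions: piperidine/AcOH (10 mol % each), 4 Å MS, toluene, 80 °C
Reagents that add atoms: none
Why: The Knoevenagel condensation should work because the lactone CH2 is doubly activated (aryl and ester carbonyl), and the Z isomer, with its aryl group turned away from the pyranone oxygen, should prevail under these equilibrating conditions.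

Step 8
Reactants: 12 methyl 2,4,6-trihydroxybenzoate
Product: 13 methyl 2,4-bis(benzyloxy)-6-hydroxybenzoate
Conditions: BnBr (2.1 equiv), K2CO3, acetone, reflux
Reagents that add atoms: benzyl bromide BrCc1ccccc1
Why: Williamson etherification should benzylate the 4-OH and one of the two equivalent ortho hydroxyls, while the last hydroxyl is shielded by its hydrogen bond to the ester carbonyl.

Step 9
Reactants: 13 methyl 2,4-bis(benzyloxy)-6-hydroxybenzoate
Product: 14 2,4-bis(benzyloxy)-6-hydroxybenzoic acid
Conditions: KOH, EtOH/H2O, reflux; then 1 M HCl, 0 °C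
Reagents that add atoms: potassium hydroxide [K+].[OH-]
Why: Saponification of the hindered ester needs hot alkali, which the benzyl ethers tolerate, and cold acidification avoids decarboxylation of the electron-rich salicylic acid.

Step 10
Reactants: 14 2,4-bis(benzyloxy)-6-hydroxybenzoic acid
Product: 15 pentafluorophenyl 2,4-bis(benzyloxy)-6-hydroxybenzoate
Conditions: C6F5OH, DCC, EtOAc, 0 °C to rt
Reagents that add atoms: pentafluorophenol Oc1c(F)c(F)c(F)c(F)c1F
Why: Carbodiimide esterification should give the active ester, because the chelated and hindered ortho hydroxyl does not compete with the far more acidic pentafluorophenol.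

Step 11
Reactants: 11 (Z)-4-benzyloxybenzylidene lactone; 15 pentafluorophenyl 2,4-bis(benzyloxy)-6-hydroxybenzoate
Product: 17 spiro β-keto lactone (2S,3R in flavanone numbering; C2 has the spatial arrangement of 2R in the target; C2 aryl cis to the lactone carbonyl), via oxa-Michael adduct 16 (not isolated)
Conditions: quinidine-derived 3,5-bis(trifluoromethyl)phenyl squaramide (10 mol %), Na2CO3 (1.2 equiv), 4 Å MS, toluene, 0 °C to rt, slow addition of 15
Reagents that add atoms: none
Why: Proposed new method: the quinuclidine nitrogen of the catalyst takes the proton of the chelated phenol of 15 while the squaramide NH groups bind the lactone carbonyl of 11, the phenoxide adds to the benzylidene carbon (oxa-Michael addition, O1–C2), and the aromatic 2-oxidobenzofuran enolate of 16 attacks the adjacent pentafluorophenyl ester through C3 (Dieckmann-type C-acylation, C3–C4) with irreversible loss of pentafluorophenoxide, which Na2CO3 scavenges. The closest known reaction types are the bifunctional-amine-catalysed domino oxa-Michael/1,6-addition and oxa-Michael/aldol annulations of ortho-functionalised phenols with 3-ylidene oxindoles or benzofuranones, which give spiro chromans, and the base-mediated Michael/Dieckmann annulation of salicylate or thiosalicylate esters with acrylates; new is the active ester as terminator on a catalyst-bound lactone enolate. One ring is closed, the six-membered dihydropyranone ring C of the flavanone unit, by a 6-(enolexo)-exo-trig addition–elimination that follows the intermolecular C–O bond formation. C2 is controlled by the catalyst, which shields one face of the bound acceptor; as the oxa-Michael step is reversible, the faster-cyclising catalyst-bound adduct is drained (Curtin–Hammett situation), and spiro C3 is controlled by the substrate through a chair-like transition state with the C2 aryl group pseudo-equatorial and anti to the flavone ring. The product cannot racemise because quaternary C3 carries no proton for a retro-oxa-Michael reaction, and the C3 configuration is inconsequential since it is reset in step 13. Regioselectivity (O1 to C2, C4 to C3) is secured by the polarisation of C2=C3 by the lactone carbonyl, C- over O-acylation by ring size (six against eight members), and self-condensation of 15 is held back by its two ortho substituents, its chelated hydroxyl and its slow addition.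

Step 12
Reactants: 17 spiro β-keto lactone
Product: 19 lithium 7''-sulfate of the benzyl 3-carboxylate (2S,3R; all other phenols protected), via lithium phenoxide 18 (not isolated)
Conditions: BnOH (1.05 equiv)/n-BuLi (1.0 equiv), THF, -40 to 0 °C; then SO3·pyridine (3 equiv), DMF, 0 °C to rt
Reagents that add atoms: benzyl alcohol OCc1ccccc1; n-butyllithium [Li]CCCC; sulfur trioxide pyridine complex [O-]S(=O)(=O)[n+]1ccccc1
Why: Alcoholysis of the strained aryl lactone by an alkoxide is driven by release of the much less basic 7''-phenoxide (attack at the doubly ortho-substituted and electron-rich C4 ketone should be slower), this only free phenoxide is O-sulfated in situ by the SO3 complex, and both stereocentres stay untouched because C3 is still quaternary.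

Step 13
Reactants: 19 lithium 7''-sulfate of the benzyl 3-carboxylate
Product: 22 (2R,3S)-naringenin-(3→8'')-luteolin 7''-O-sulfate (target), via keto acid salt 20 (not isolated), via lithium salt 21 (not isolated)
Conditions: H2 (1 atm), Pd(OH)2/C, THF/MeOH, rt; filter, 30 °C; then HCl (1.0 equiv), MeOH, 0 °C, Sephadex LH-20
Reagents that add atoms: none
Why: Catalytic hydrogenolysis removes the four benzyl ethers, the benzyl ester and the diphenylmethylene ketal, the liberated β-keto acid loses CO2 (decarboxylation through the cyclic transition state, relactonisation being impossible because O7'' is sulfated), and the enol ketonises under thermodynamic control to the 2,3-trans (2R,3S) isomer with both aryl groups equatorial while C2 is untouched.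

**Compound list**
1 | luteolin | O=c1cc(-c2ccc(O)c(O)c2)oc2cc(O)cc(O)c12 | starting material
2 | 3',4'-O-diphenylmethylene-luteolin | O=c1cc(-c2ccc3c(c2)OC(c2ccccc2)(c2ccccc2)O3)oc2cc(O)cc(O)c12 | intermediate
3 | 7-O-allyl-3',4'-O-diphenylmethylene-luteolin | O=c1cc(-c2ccc3c(c2)OC(c2ccccc2)(c2ccccc2)O3)oc2cc(OCC=C)cc(O)c12 | intermediate
4 | 7-O-allyl-5-O-benzyl-3',4'-O-diphenylmethylene-luteolin | O=c1cc(-c2ccc3c(c2)OC(c2ccccc2)(c2ccccc2)O3)oc2cc(OCC=C)cc(OCc3ccccc3)c12 | intermediate
5 | 8-C-allyl-5-O-benzyl-3',4'-O-diphenylmethylene-luteolin | O=c1cc(-c2ccc3c(c2)OC(c2ccccc2)(c2ccccc2)O3)oc2c(CC=C)c(O)cc(OCc3ccccc3)c12 | intermediate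
6 | 8-(2,3-dihydroxypropyl) diol (racemic, not isolated) | O=c1cc(-c2ccc3c(c2)OC(c2ccccc2)(c2ccccc2)O3)oc2c(CC(O)CO)c(O)cc(OCc3ccccc3)c12 | intermediate
7 | (flavon-8-yl)acetaldehyde (not isolated) | O=c1cc(-c2ccc3c(c2)OC(c2ccccc2)(c2ccccc2)O3)oc2c(CC=O)c(O)cc(OCc3ccccc3)c12 | intermediate
8 | lactol fused to C7–C8 (racemic) | O=c1cc(-c2ccc3c(c2)OC(c2ccccc2)(c2ccccc2)O3)oc2c3CC(O)Oc3cc(OCc3ccccc3)c12 | intermediate
9 | lactone (benzofuran-2(3H)-one fused to C7–C8) | O=c1cc(-c2ccc3c(c2)OC(c2ccccc2)(c2ccccc2)O3)oc2c3CC(=O)Oc3cc(OCc3ccccc3)c12 | intermediate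
10 | 4-(benzyloxy)benzaldehyde | O=Cc1ccc(OCc2ccccc2)cc1 | starting material
11 | (Z)-4-benzyloxybenzylidene lactone | O=c1cc(-c2ccc3c(c2)OC(c2ccccc2)(c2ccccc2)O3)oc2c3/C(=C/c4ccc(OCc5ccccc5)cc4)C(=O)Oc3cc(OCc3ccccc3)c12 | intermediate
12 | methyl 2,4,6-trihydroxybenzoate | COC(=O)c1c(O)cc(O)cc1O | starting material
13 | methyl 2,4-bis(benzyloxy)-6-hydroxybenzoate | COC(=O)c1c(O)cc(OCc2ccccc2)cc1OCc1ccccc1 | intermediate
14 | 2,4-bis(benzyloxy)-6-hydroxybenzoic acid | OC(=O)c1c(O)cc(OCc2ccccc2)cc1OCc1ccccc1 | intermediate
15 | pentafluorophenyl 2,4-bis(benzyloxy)-6-hydroxybenzoate | O=C(Oc1c(F)c(F)c(F)c(F)c1F)c1c(O)cc(OCc2ccccc2)cc1OCc1ccccc1 | intermediate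
16 | oxa-Michael adduct (reacts through its enolate, C3 undefined, not isolated) | O=C(Oc1c(F)c(F)c(F)c(F)c1F)c1c(OCc2ccccc2)cc(OCc2ccccc2)cc1O[C@@H](c1ccc(OCc2ccccc2)cc1)C1C(=O)Oc2cc(OCc3ccccc3)c3c(=O)cc(-c4ccc5c(c4)OC(c4ccccc4)(c4ccccc4)O5)oc3c12 | intermediate
17 | spiro β-keto lactone (2S,3R) | O=C1c2c(OCc3ccccc3)cc(OCc3ccccc3)cc2O[C@@H](c2ccc(OCc3ccccc3)cc2)[C@@]13C(=O)Oc4cc(OCc5ccccc5)c5c(=O)cc(-c6ccc7c(c6)OC(c6ccccc6)(c6ccccc6)O7)oc5c34 | intermediate
18 | lithium 7''-phenoxide of the benzyl 3-carboxylate (2S,3R, not isolated) | O=C1c2c(OCc3ccccc3)cc(OCc3ccccc3)cc2O[C@@H](c2ccc(OCc3ccccc3)cc2)[C@]1(C(=O)OCc1ccccc1)c1c([O-])cc(OCc2ccccc2)c2c(=O)cc(-c3ccc4c(c3)OC(c3ccccc3)(c3ccccc3)O4)oc12.[Li+] | intermediate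
19 | lithium 7''-sulfate of the benzyl 3-carboxylate (2S,3R) | O=C1c2c(OCc3ccccc3)cc(OCc3ccccc3)cc2O[C@@H](c2ccc(OCc3ccccc3)cc2)[C@]1(C(=O)OCc1ccccc1)c1c(OS(=O)(=O)[O-])cc(OCc2ccccc2)c2c(=O)cc(-c3ccc4c(c3)OC(c3ccccc3)(c3ccccc3)O4)oc12.[Li+] | intermediate
20 | deprotected 3-carboxylic acid, lithium 7''-sulfate (2S,3R, not isolated) | O=C1c2c(O)cc(O)cc2O[C@@H](c2ccc(O)cc2)[C@]1(C(=O)O)c1c(OS(=O)(=O)[O-])cc(O)c2c(=O)cc(-c3ccc(O)c(O)c3)oc12.[Li+] | intermediate
21 | lithium salt of the target (2R,3S, not isolated) | O=C1c2c(O)cc(O)cc2O[C@@H](c2ccc(O)cc2)[C@@H]1c1c(OS(=O)(=O)[O-])cc(O)c2c(=O)cc(-c3ccc(O)c(O)c3)oc12.[Li+] | intermediate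
22 | (2R,3S)-naringenin-(3→8'')-luteolin 7''-O-sulfate | O=C1c2c(O)cc(O)cc2O[C@@H](c2ccc(O)cc2)[C@@H]1c1c(OS(=O)(=O)O)cc(O)c2c(=O)cc(-c3ccc(O)c(O)c3)oc12 | target

Total step count: 13. Longest linear sequence: 10 steps (steps 1–7 and 11–13).

**Steps most likely to fail**

**Step 11 (key step).**
- What may go wrong: the oxa-Michael adduct may revert faster than the crowded enolate is acylated, facial selectivity may be poor through a carbonate-mediated background reaction, or the active ester may oligomerise.
- Fallback idea: bring in C4 one oxidation level lower, as the less hindered aldehyde, and use only known reaction types. The fallback sets out from 11.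
- Commercial 2,4,6-trihydroxybenzaldehyde is dibenzylated (BnBr, K2CO3, acetone) to 2,4-bis(benzyloxy)-6-hydroxybenzaldehyde F1.
- F1 undergoes with 11 the established bifunctional-amine-catalysed domino oxa-Michael/aldol reaction of salicylaldehydes with electron-poor alkenes. This gives the spiro chroman-4-ol F2, in which the same two bonds are formed.
- Dess–Martin oxidation of the secondary alcohol comes back to the route at 17.

**Step 12.**
- What may go wrong: the alkoxide may attack the C4 ketone (retro-Dieckmann opening), the acyl group may shift from C3 to the freed phenoxide, or sulfation of the very crowded phenoxide may be so slow that the lactone re-forms on work-up.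
- Fallback idea: remove the extra carbon before the sulfation, so that the phenol sits next to a tertiary instead of a quaternary carbon. The fallback sets out from 17.
- LiOH in aqueous THF at 0 °C opens the lactone, and buffering to pH 5 gives the protected β-keto acid F3.
- F3 loses CO2 at room temperature and equilibrates to the protected trans flavanone–flavone with free 7''-OH F4.
- Sulfation with SO3·pyridine in pyridine and neutralisation with LiOH give the protected lithium 7''-sulfate F5.
- Hydrogenolysis over Pd(OH)2/C comes back to the route at 21.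

**Step 4.**
- What may go wrong: the allyl group may migrate to C6 in competition with C8, or the product may cyclise thermally.
- Fallback idea: replace the sigmatropic shift by halogenation and cross-coupling. The fallback sets out from 4.
- Iodination of the fully O-alkylated ring A with N-iodosuccinimide and catalytic CF3CO2H in MeCN, which is known to go to C8 in such flavones, gives the 8-iodide F6.
- Stille coupling with allyltributylstannane (Pd(PPh3)4, CuI, CsF, DMF) gives the 8-C-allyl-7-O-allyl flavone F7.
- O-deallylation catalysed by zerovalent palladium (Pd(PPh3)4, morpholine, THF) removes only the allyl ether and comes back to the route at 5.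

**Further compounds**
F1 | step 11 | 2,4-bis(benzyloxy)-6-hydroxybenzaldehyde | O=Cc1c(O)cc(OCc2ccccc2)cc1OCc1ccccc1
F2 | step 11 | spiro chroman-4-ol (C2 and C3 as in 17, C4 epimers converge on oxidation) | OC1c2c(OCc3ccccc3)cc(OCc3ccccc3)cc2O[C@@H](c2ccc(OCc3ccccc3)cc2)[C@@]13C(=O)Oc4cc(OCc5ccccc5)c5c(=O)cc(-c6ccc7c(c6)OC(c6ccccc6)(c6ccccc6)O7)oc5c34
F3 | step 12 | protected β-keto acid (2S,3R) | O=C1c2c(OCc3ccccc3)cc(OCc3ccccc3)cc2O[C@@H](c2ccc(OCc3ccccc3)cc2)[C@]1(C(=O)O)c1c(O)cc(OCc2ccccc2)c2c(=O)cc(-c3ccc4c(c3)OC(c3ccccc3)(c3ccccc3)O4)oc12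
F4 | step 12 | protected trans flavanone–flavone with free 7''-OH (2R,3S) | O=C1c2c(OCc3ccccc3)cc(OCc3ccccc3)cc2O[C@@H](c2ccc(OCc3ccccc3)cc2)[C@@H]1c1c(O)cc(OCc2ccccc2)c2c(=O)cc(-c3ccc4c(c3)OC(c3ccccc3)(c3ccccc3)O4)oc12
F5 | step 12 | protected lithium 7''-sulfate (2R,3S) | O=C1c2c(OCc3ccccc3)cc(OCc3ccccc3)cc2O[C@@H](c2ccc(OCc3ccccc3)cc2)[C@@H]1c1c(OS(=O)(=O)[O-])cc(OCc2ccccc2)c2c(=O)cc(-c3ccc4c(c3)OC(c3ccccc3)(c3ccccc3)O4)oc12.[Li+]
F6 | step 4 | 8-iodo-7-O-allyl-5-O-benzyl-3',4'-O-diphenylmethylene-luteolin | O=c1cc(-c2ccc3c(c2)OC(c2ccccc2)(c2ccccc2)O3)oc2c(I)c(OCC=C)cc(OCc3ccccc3)c12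
F7 | step 4 | 8-C-allyl-7-O-allyl-5-O-benzyl-3',4'-O-diphenylmethylene-luteolin | O=c1cc(-c2ccc3c(c2)OC(c2ccccc2)(c2ccccc2)O3)oc2c(CC=C)c(OCC=C)cc(OCc3ccccc3)c12
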